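**Retrosynthetic overview**

1. 14‑O‑Acetylandrographolide ⇒ alkylidene lactone 33 (desilylation, C14 acetylation, acetonide removal last) ⇒ C12=C13 by aldol–dehydration of aldehyde 27 with silyloxy lactone 29.
2. 27 ⇒ ring B ketone 18: C9–C11 by α′‑alkylation of the Saegusa enone 20 (the C6=C7 alkene blocks C7), C8=C17 by Wittig methylenation.
3. Feature used: C10, the quaternary fusion carbon of rings A and B, carries the C20 methyl trans to H5, and C1 lies β to the C3 oxygen. The C1–C10 bond is therefore cut to a C10=C20 methylene on ring B and a C3 vinyl ketone (14), closed by a hydrogen‑atom‑transfer radical 6‑endo cyclisation.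
4. 14 ⇒ ester 9: one dianionic Ireland–Claisen rearrangement makes the C4–C5 bond, both stereocentres and the C10 methylene. The acid part is an Evans syn‑aldol unit whose C3 carbinol steers the face and ends as the C3 ketone; the allylic alcohol 3 comes from Birch reduction of 3‑methoxybenzyl alcohol.
5. Ring order: ring B (from the arene) → ring A (key step) → lactone ring attached last as an intact chiral‑pool unit.

Key step: step 9

Remark: labdane numbering of the target is used for all intermediates; the C12 carbinol centre of 31 and 32 is an epimeric mixture, which is immaterial because it is removed in step 22.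

**Route**

Step 1
Reactants: 1 3‑methoxybenzyl alcohol
Product: 2 (5‑methoxycyclohexa‑1,4‑dien‑1‑yl)methanol
Conditions: Li, NH3(l), THF, t‑BuOH, −78 → −33 °C; NH4Cl
Reagents that add atoms: none
Why: Birch reduction gives the 1,4‑diene that keeps the methoxy‑ and hydroxymethyl‑bearing carbons unsaturated, and the benzylic C–O bond should survive because the alcohol is present as its lithium alkoxide.

Step 2
Reactants: 2 (5‑methoxycyclohexa‑1,4‑dien‑1‑yl)methanol
Product: 3 (1,4‑dioxaspiro[4.5]dec‑7‑en‑7‑yl)methanol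
Conditions: ethylene glycol, p‑TsOH·H2O (cat.), CH2Cl2, 0 → 23 °C
Reagents that add atoms: ethylene glycol, OCCO
Why: Acid‑catalysed ketalisation of the enol ether (C‑protonation at C7, capture of the oxocarbenium ion by the diol) should give the β,γ‑unsaturated dioxolane without moving the C10=C5 alkene, since a ketal offers no conjugation.

Step 3
Reactants: 4 (R)‑4‑benzyl‑3‑propionyloxazolidin‑2‑one; 5 acrolein
Product: 7 (R)‑4‑benzyl‑3‑[(2R,3S)‑3‑hydroxy‑2‑methylpent‑4‑enoyl]oxazolidin‑2‑one, via Z‑dibutylboron enolate 6 (not isolated)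
Conditions: n‑Bu2BOTf, EtN(CHMe2)2, CH2Cl2, 0 °C; 5, −78 → 0 °C; pH 7 buffer, MeOH, H2O2
Reagents that add atoms: none
Why: Evans syn‑aldol reaction, in which the Z‑boron enolate reacts through a Zimmerman–Traxler chair on the face remote from the benzyl group, should give the (2R,3S) adduct and thus the (3S) carbinol that later steers the Claisen step.

Step 4
Reactants: 3 (1,4‑dioxaspiro[4.5]dec‑7‑en‑7‑yl)methanol; 7 aldol adduct
Product: 9 (1,4‑dioxaspiro[4.5]dec‑7‑en‑7‑yl)methyl (2R,3S)‑3‑hydroxy‑2‑methylpent‑4‑enoate, via lithium alkoxide 8 (not isolated)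
Conditions: 3 (2 equiv), n‑BuLi (1.5 equiv), THF, −78 → 0 °C; 7, −20 → 0 °C; NH4Cl aq.
Reagents that add atoms: none
Why: Transesterification of the imide by a lithium alkoxide (exocyclic acyl substitution, as in auxiliary removal by lithium benzyloxide) joins the two fragments at low temperature, where retro‑aldol cleavage of the aldolate should be slow.

Step 5
Reactants: 9 allylic β‑hydroxy ester
Product: 11 (2S,3S)‑3‑hydroxy‑2‑methyl‑2‑[(8S)‑7‑methylidene‑1,4‑dioxaspiro[4.5]decan‑8‑yl]pent‑4‑enoic acid, via chelated dilithium dianion 10 (not isolated)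
Conditions: LiN(CHMe2)2 (2.5 equiv), THF, −78 → −20 °C; then 23 → 50 °C; NH4Cl aq., citric acid to pH 4
Reagents that add atoms: none
Why: Dianionic Ireland–Claisen rearrangement: lithium bridging the C3 alkoxide and the enolate oxygen fixes C3 cis to O–Li, the allyl terminus C5 bonds to the enolate face anti to the C3 vinyl group of this chelate (as in Fráter–Seebach alkylations), which sets C4, and the chair transition state with ring carbon C6 equatorial sets C5 relative to C4 and turns C20 into the methylene on C10; Me3SiCl is withheld so that the chelate persists.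

Step 6
Reactants: 11 hydroxy acid
Product: 12 (2R,3S)‑2‑methyl‑2‑[(8S)‑7‑methylidene‑1,4‑dioxaspiro[4.5]decan‑8‑yl]pent‑4‑ene‑1,3‑diol
Conditions: LiAlH4, THF, 0 → 65 °C; H2O, NaOH aq.
Reagents that add atoms: none
Why: LiAlH4 reduction of the carboxylic acid gives the primary C19 alcohol, and the isolated alkenes and the dioxolane are inert to it.

Step 7
Reactants: 12 diol
Product: 13 (3S,4R)‑5‑(tert‑butyldimethylsilyloxy)‑4‑methyl‑4‑[(8S)‑7‑methylidene‑1,4‑dioxaspiro[4.5]decan‑8‑yl]pent‑1‑en‑3‑ol
Conditions: TBSCl, imidazole, CH2Cl2, 0 °C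
Reagents that add atoms: tert‑butyldimethylsilyl chloride, CC(C)(C)[Si](C)(C)Cl
Why: Imidazole‑promoted silylation should take the primary C19 hydroxyl selectively, because the secondary C3 hydroxyl is flanked by the quaternary C4.

Step 8
Reactants: 13 allylic alcohol
Product: 14 (4R)‑5‑(tert‑butyldimethylsilyloxy)‑4‑methyl‑4‑[(8S)‑7‑methylidene‑1,4‑dioxaspiro[4.5]decan‑8‑yl]pent‑1‑en‑3‑one
Conditions: Dess–Martin periodinane, pyridine, CH2Cl2, 0 → 23 °C
Reagents that add atoms: none
Why: Dess–Martin oxidation of the secondary allylic alcohol gives the vinyl ketone under buffered conditions and removes the C3 stereocentre once its relay role is over, while the quaternary C4 rules out enolisation.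

Step 9
Reactants: 14 methylenecyclohexane vinyl ketone
Product: 15 trans‑decalin‑3‑one (C8 dioxolane, C19 OTBS)
Conditions: Fe(acac)3 (0.3 equiv), PhSiH3 (2.5 equiv), EtOH/ethylene glycol (5:1), 0.02 M, 60 °C
Reagents that add atoms: none
Why: The iron hydride formed from Fe(acac)3 and PhSiH3 in ethanol transfers a hydrogen atom to C20 of the electron‑rich C10=C20 methylene, which makes the C20 methyl and a tertiary C10 radical; this nucleophilic radical adds to the unsubstituted terminus C1 of the vinyl ketone, and the C2 α‑keto radical is reduced by divalent iron to the enolate and protonated by ethanol. The closest known reaction type is the metal‑hydride hydrogen‑atom‑transfer reductive olefin–enone coupling in its intramolecular form, which is established for quaternary carbons and trans‑decalins. Ring A closes in the 6‑endo‑trig mode (C1 and C2 both end up in the ring), preferred over 5‑exo attack at C2 because only attack at C1 is polarity‑matched and gives a stabilised radical. The new stereocentre C10 is set by a chair‑like transition state in which the C5–C4 bond and the forming C10–C1 bond are both equatorial on ring B, so that the C20 methyl becomes axial and trans to H5 (trans ring fusion), and the C4 configuration from step 5 places CH2OTBS axial on ring A. The step needs hydrogen‑atom transfer to the 1,1‑disubstituted alkene and not to the enone, which the electron‑rich character of that alkene secures, and it needs ring closure to outrun a second hydrogen‑atom transfer, which the intramolecular six‑membered closure at high dilution secures.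

Step 10
Reactants: 15 trans‑decalin‑3‑one
Product: 16 equatorial C3 alcohol (C8 dioxolane, C19 OTBS)
Conditions: NaBH4, MeOH/CH2Cl2, −20 → 0 °C
Reagents that add atoms: none
Why: In this NaBH4 reduction hydride adds axially to C3 from the face opposite the axial C4 CH2OTBS group, as in 4,4‑disubstituted 3‑keto terpenoids, which should give the equatorial alcohol cis to C19.

Step 11
Reactants: 16 C3 alcohol
Product: 17 3,19‑dihydroxy C8 ketone
Conditions: 1 M HCl, THF, 23 °C
Reagents that add atoms: water, O
Why: Aqueous acid hydrolysis cleaves the dioxolane and the primary silyl ether in one operation, freeing the C8 ketone and the 3,19‑diol.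

Step 12
Reactants: 17 keto diol
Product: 18 3,19‑O‑isopropylidene C8 ketone
Conditions: 2,2‑dimethoxypropane, PPTS (cat.), acetone, 23 °C
Reagents that add atoms: 2,2‑dimethoxypropane, COC(C)(C)OC
Why: Acid‑catalysed transacetalisation closes the six‑membered acetonide between the equatorial C3 hydroxyl and the axial C19 hydroxymethyl, which are gauche, and leaves the ketone free in acetone as solvent.

Step 13
Reactants: 18 acetonide ketone
Product: 19 C7–C8 trimethylsilyl enol ether
Conditions: Me3SiCl, LiN(CHMe2)2, THF, −78 °C (internal quench)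
Reagents that add atoms: chlorotrimethylsilane, C[Si](C)(C)Cl
Why: Kinetic enolisation with in situ silylation should occur at the unhindered C7 methylene and not at C9, which is flanked by the quaternary C10.

Step 14
Reactants: 19 silyl enol ether
Product: 20 C6=C7 enone (8‑ketone)
Conditions: Pd(OAc)2 (1.1 equiv), MeCN, 23 °C
Reagents that add atoms: none
Why: Saegusa–Ito oxidation (palladation of the silyl enol ether, then β‑hydride elimination) gives the enone, which removes the acidic C7 hydrogens so that only C9 can be enolised next.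

Step 15
Reactants: 20 enone
Product: 22 C9‑alkylated enone (CH2CO2t‑Bu trans to the C10 methyl; 9‑epi), via lithium dienolate 21 (not isolated)
Conditions: LiN(CHMe2)2, THF, −78 °C; BrCH2CO2t‑Bu, DMPU, −78 → −30 °C
Reagents that add atoms: tert‑butyl bromoacetate, CC(C)(C)OC(=O)CBr
Why: Kinetic α′‑deprotonation gives the cross‑conjugated dienolate, which is alkylated at C9 by the reactive α‑bromo ester from the face opposite the axial C10 methyl, so the side chain should first enter trans to that methyl.

Step 16
Reactants: 22 alkylated enone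
Product: 24 saturated keto ester (C9 side chain equatorial and cis to the C10 methyl), via 9‑epi keto ester 23 (not isolated)
Conditions: H2 (1 atm), Pd/C, EtOAc, 23 °C; filter; NaOMe (cat.), MeOH, 23 °C
Reagents that add atoms: none
Why: Heterogeneous hydrogenation saturates the enone alkene, and base epimerisation through the C8–C9 enolate should then move the side chain to the equatorial position, where it avoids the 1,3‑diaxial contacts with H5 and H7; the minor epimer can be re‑equilibrated.

Step 17
Reactants: 24 keto ester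
Product: 25 8(17)‑methylene tert‑butyl ester
Conditions: Ph3PCH3Br, KOt‑Bu, toluene, 0 → 70 °C
Reagents that add atoms: methyltriphenylphosphonium bromide, C[P+](c1ccccc1)(c1ccccc1)c1ccccc1.[Br-]
Why: Wittig methylenation of the hindered C8 ketone with the unstabilised ylide installs the exocyclic C8=C17 alkene, and the tert‑butyl ester is too hindered to be attacked.

Step 18
Reactants: 25 methylene ester
Product: 26 C12 primary alcohol
Conditions: LiAlH4, THF, 0 °C; H2O, NaOH aq.
Reagents that add atoms: none
Why: LiAlH4 reduction of the ester gives the primary alcohol and leaves the acetonide and the 1,1‑disubstituted alkene untouched.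

Step 19
Reactants: 26 alcohol
Product: 27 C12 aldehyde
Conditions: Dess–Martin periodinane, pyridine, CH2Cl2, 0 → 23 °C
Reagents that add atoms: none
Why: Dess–Martin oxidation gives the aldehyde without acid or base that could move the exocyclic alkene or open the acetonide.

Step 20
Reactants: 28 (S)‑4‑hydroxydihydrofuran‑2(3H)‑one
Product: 29 (S)‑4‑(tert‑butyldimethylsilyloxy)dihydrofuran‑2(3H)‑one
Conditions: TBSCl, imidazole, DMF, 23 °C
Reagents that add atoms: tert‑butyldimethylsilyl chloride, CC(C)(C)[Si](C)(C)Cl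
Why: Standard silylation of the secondary alcohol; the C14 stereocentre of the target is taken unchanged from this lactone.

Step 21
Reactants: 29 silyloxy lactone; 27 aldehyde
Product: 31 aldol adduct (12RS; C13 trans to OTBS), via lactone lithium enolate 30 (not isolated)
Conditions: 29, LiN(CHMe2)2, THF, −78 °C; 27, −78 °C; AcOH
Reagents that add atoms: none
Why: Aldol addition of the lactone lithium enolate at −78 °C, where β‑elimination of the silyloxy group should be slow, forms the C12–C13 bond anti to the silyloxy group, and both new centres are lost in the next step.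

Step 22
Reactants: 31 aldol adduct
Product: 33 14‑O‑TBS‑3,19‑O‑isopropylideneandrographolide, via C12 mesylate 32 (not isolated)
Conditions: MsCl, Et3N, CH2Cl2, 0 °C; DBU, 0 → 23 °C
Reagents that add atoms: none
Why: Mesylation followed by E1cB elimination through the lactone enolate gives the conjugated exocyclic alkene, and the E isomer is expected because it keeps C11 away from the lactone carbonyl oxygen.

Step 23
Reactants: 33 silyl ether
Product: 34 3,19‑O‑isopropylideneandrographolide
Conditions: HF·pyridine, pyridine, THF, 0 → 23 °C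
Reagents that add atoms: none
Why: Buffered fluoride cleavage removes the allylic silyl ether without acid strong enough to open the acetonide and without base that could trigger loss of the C14 oxygen.

Step 24
Reactants: 34 C14 alcohol
Product: 35 14‑O‑acetyl‑3,19‑O‑isopropylideneandrographolide
Conditions: Ac2O, pyridine, DMAP (cat.), CH2Cl2, 0 °C
Reagents that add atoms: acetic anhydride, CC(=O)OC(C)=O
Why: Acylation takes the only free hydroxyl (C14), since the C3 and C19 hydroxyls are masked in the acetonide.

Step 25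
Reactants: 35 acetonide acetate
Product: 36 14‑O‑acetylandrographolide (CNP0077248.1)
Conditions: AcOH/H2O (7:3), 23 °C
Reagents that add atoms: none
Why: Mild aqueous acetic acid hydrolyses the 1,3‑diol acetonide while the allylic acetate should stay in place.

**Compound list**

1 | 3‑methoxybenzyl alcohol | COc1cccc(CO)c1 | starting material
2 | (5‑methoxycyclohexa‑1,4‑dien‑1‑yl)methanol | COC1=CCC=C(CO)C1 | intermediate
3 | (1,4‑dioxaspiro[4.5]dec‑7‑en‑7‑yl)methanol (ring B: C8 ketal, C9 CH2, C10=C5 alkene, C20 CH2OH) | OCC1=CCCC2(C1)OCCO2 | intermediate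
4 | (R)‑4‑benzyl‑3‑propionyloxazolidin‑2‑one | CCC(=O)N1[C@H](Cc2ccccc2)COC1=O | starting material
5 | acrolein | C=CC=O | starting material
6 | Z‑dibutylboron enolate of 4 | C/C=C(\OB(CCCC)CCCC)N1[C@H](Cc2ccccc2)COC1=O | intermediate (not isolated)
7 | (R)‑4‑benzyl‑3‑[(2R,3S)‑3‑hydroxy‑2‑methylpent‑4‑enoyl]oxazolidin‑2‑one | C=C[C@H](O)[C@@H](C)C(=O)N1[C@H](Cc2ccccc2)COC1=O | intermediate
8 | lithium alkoxide of 3 | [Li+].[O-]CC1=CCCC2(C1)OCCO2 | intermediate (not isolated)
9 | (1,4‑dioxaspiro[4.5]dec‑7‑en‑7‑yl)methyl (2R,3S)‑3‑hydroxy‑2‑methylpent‑4‑enoate | C=C[C@H](O)[C@@H](C)C(=O)OCC1=CCCC2(C1)OCCO2 | intermediate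
10 | dilithium alkoxide–enolate of 9 (C3 cis to the enolate O–Li) | [Li+].[Li+].C=C[C@H]([O-])/C(C)=C(\[O-])OCC1=CCCC2(C1)OCCO2 | intermediate (not isolated)
11 | (2S,3S)‑3‑hydroxy‑2‑methyl‑2‑[(8S)‑7‑methylidene‑1,4‑dioxaspiro[4.5]decan‑8‑yl]pent‑4‑enoic acid (C19 acid, C3 carbinol, C4 quaternary, C5, C10=CH2) | C=C[C@H](O)[C@@](C)(C(=O)O)[C@H]1CCC2(OCCO2)CC1=C | intermediate
12 | (2R,3S)‑2‑methyl‑2‑[(8S)‑7‑methylidene‑1,4‑dioxaspiro[4.5]decan‑8‑yl]pent‑4‑ene‑1,3‑diol | C=C[C@H](O)[C@@](C)(CO)[C@H]1CCC2(OCCO2)CC1=C | intermediate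
13 | (3S,4R)‑5‑(tert‑butyldimethylsilyloxy)‑4‑methyl‑4‑[(8S)‑7‑methylidene‑1,4‑dioxaspiro[4.5]decan‑8‑yl]pent‑1‑en‑3‑ol | C=C[C@H](O)[C@@](C)(CO[Si](C)(C)C(C)(C)C)[C@H]1CCC2(OCCO2)CC1=C | intermediate
14 | (4R)‑5‑(tert‑butyldimethylsilyloxy)‑4‑methyl‑4‑[(8S)‑7‑methylidene‑1,4‑dioxaspiro[4.5]decan‑8‑yl]pent‑1‑en‑3‑one (key‑step precursor) | C=CC(=O)[C@@](C)(CO[Si](C)(C)C(C)(C)C)[C@H]1CCC2(OCCO2)CC1=C | intermediate
15 | trans‑decalin‑3‑one: C8 ethylene ketal, C10 axial methyl trans to H5, C4 with equatorial methyl and axial CH2OTBS cis to the C10 methyl (key‑step product) | O=C1CC[C@@]2(C)CC3(OCCO3)CC[C@@H]2[C@]1(C)CO[Si](C)(C)C(C)(C)C | intermediate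
16 | as 15 with equatorial C3 hydroxyl cis to C19 | O[C@@H]1CC[C@@]2(C)CC3(OCCO3)CC[C@@H]2[C@]1(C)CO[Si](C)(C)C(C)(C)C | intermediate
17 | 3,19‑dihydroxy trans‑decalin‑8‑one | O[C@@H]1CC[C@@]2(C)CC(=O)CC[C@@H]2[C@]1(C)CO | intermediate
18 | 3,19‑O‑isopropylidene trans‑decalin‑8‑one | O1[C@@H]2CC[C@@]3(C)CC(=O)CC[C@@H]3[C@]2(C)COC1(C)C | intermediate
19 | C7–C8 trimethylsilyl enol ether of 18 | O1[C@@H]2CC[C@@]3(C)CC(O[Si](C)(C)C)=CC[C@@H]3[C@]2(C)COC1(C)C | intermediate
20 | C6=C7 enone (8‑ketone), acetonide | O1[C@@H]2CC[C@@]3(C)CC(=O)C=C[C@@H]3[C@]2(C)COC1(C)C | intermediate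
21 | lithium cross‑conjugated dienolate of 20 (C8–O, C8=C9) | [Li+].O1[C@@H]2CC[C@@]3(C)C=C([O-])C=C[C@@H]3[C@]2(C)COC1(C)C | intermediate (not isolated)
22 | C9 tert‑butoxycarbonylmethyl enone, side chain trans to the C10 methyl (9‑epi) | O1[C@@H]2CC[C@@]3(C)[C@@H](CC(=O)OC(C)(C)C)C(=O)C=C[C@@H]3[C@]2(C)COC1(C)C | intermediate
23 | saturated 8‑keto tert‑butyl ester, 9‑epi | O1[C@@H]2CC[C@@]3(C)[C@@H](CC(=O)OC(C)(C)C)C(=O)CC[C@@H]3[C@]2(C)COC1(C)C | intermediate (not isolated)
24 | saturated 8‑keto tert‑butyl ester, C9 side chain equatorial and cis to the C10 methyl | O1[C@@H]2CC[C@@]3(C)[C@H](CC(=O)OC(C)(C)C)C(=O)CC[C@@H]3[C@]2(C)COC1(C)C | intermediate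
25 | 8(17)‑methylene tert‑butyl ester | O1[C@@H]2CC[C@@]3(C)[C@H](CC(=O)OC(C)(C)C)C(=C)CC[C@@H]3[C@]2(C)COC1(C)C | intermediate
26 | C12 primary alcohol | O1[C@@H]2CC[C@@]3(C)[C@H](CCO)C(=C)CC[C@@H]3[C@]2(C)COC1(C)C | intermediate
27 | C12 aldehyde | O1[C@@H]2CC[C@@]3(C)[C@H](CC=O)C(=C)CC[C@@H]3[C@]2(C)COC1(C)C | intermediate
28 | (S)‑4‑hydroxydihydrofuran‑2(3H)‑one | O=C1OC[C@@H](O)C1 | starting material
29 | (S)‑4‑(tert‑butyldimethylsilyloxy)dihydrofuran‑2(3H)‑one | O=C1OC[C@@H](O[Si](C)(C)C(C)(C)C)C1 | intermediate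
30 | lithium enolate of 29 | [Li+].[O-]C1=C[C@H](O[Si](C)(C)C(C)(C)C)CO1 | intermediate (not isolated)
31 | aldol adduct (12RS; C13 trans to the C14 OTBS) | O1[C@@H]2CC[C@@]3(C)[C@H](CC(O)[C@@H]4C(=O)OC[C@H]4O[Si](C)(C)C(C)(C)C)C(=C)CC[C@@H]3[C@]2(C)COC1(C)C | intermediate
32 | C12 mesylate of 31 | O1[C@@H]2CC[C@@]3(C)[C@H](CC(OS(C)(=O)=O)[C@@H]4C(=O)OC[C@H]4O[Si](C)(C)C(C)(C)C)C(=C)CC[C@@H]3[C@]2(C)COC1(C)C | intermediate (not isolated)
33 | 14‑O‑TBS‑3,19‑O‑isopropylideneandrographolide (12E) | O1[C@@H]2CC[C@@]3(C)[C@H](C/C=C4/C(=O)OC[C@H]4O[Si](C)(C)C(C)(C)C)C(=C)CC[C@@H]3[C@]2(C)COC1(C)C | intermediate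
34 | 3,19‑O‑isopropylideneandrographolide | O1[C@@H]2CC[C@@]3(C)[C@H](C/C=C4/C(=O)OC[C@H]4O)C(=C)CC[C@@H]3[C@]2(C)COC1(C)C | intermediate
35 | 14‑O‑acetyl‑3,19‑O‑isopropylideneandrographolide | O1[C@@H]2CC[C@@]3(C)[C@H](C/C=C4/C(=O)OC[C@H]4OC(C)=O)C(=C)CC[C@@H]3[C@]2(C)COC1(C)C | intermediate
36 | 14‑O‑acetylandrographolide (CNP0077248.1) | C=C1CC[C@@H]2[C@](C)(CO)[C@H](O)CC[C@@]2(C)[C@@H]1C/C=C1/C(=O)OC[C@H]1OC(C)=O | target

**Totals**

Total step count: 25. Longest linear sequence: 23 steps (steps 1, 2, 4–19, 21–25, from 3‑methoxybenzyl alcohol).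

**Steps most likely to fail**

Step 5 (dianionic Ireland–Claisen). The lithium aldolate of 9 may fragment by retro‑aldol before the second deprotonation, the ester enolate may expel the allylic alkoxide on warming faster than it rearranges, or the lithium chelate may be too loose to bias one enolate face. The fallback is a classical Ireland–Claisen rearrangement of a neutral silyl ketene acetal, where the face is set by 1,3‑allylic strain instead of a chelate. That element is expected to send the allyl terminus to the opposite face for a given C3 configuration, so the fallback runs in the C3‑epimeric series and sets out from 3 and 5. Purchased (S)‑4‑benzyl‑3‑propionyloxazolidin‑2‑one F1 is converted into its Z‑dibutylboron enolate F2 and added to 5 under the conditions of step 3, giving the (2S,3R) syn‑aldol adduct F3. Transesterification with alkoxide 8 as in step 4 gives ester F4. LiN(CHMe2)2 (2.5 equiv) in THF at −78 °C followed by Me3SiCl/Et3N traps the dianion as the bis(trimethylsilyl) ketene acetal F5, which keeps C3 cis to the silyloxy group and should rearrange at 23 °C through the same chair. With H3 eclipsing the ketene acetal plane, the allyl terminus should bond anti to the vinyl group, and work‑up at pH 4 should give acid F6, the C3 epimer of 11 with C4 and C5 as in 11. LiAlH4 gives diol F7, TBSCl/imidazole gives silyl ether F8, and Dess–Martin oxidation erases C3 and returns to the route at 14. Because C3 stays stereogenic until then, material from the other face is a separable diastereomer.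

Step 9 (key step). The iron hydride may reduce the vinyl ketone by conjugate hydrogen‑atom transfer, a second hydrogen‑atom transfer may quench the C10 radical before ring closure (plain hydrogenation of the methylene), or closure may pass through a boat‑like arrangement and give the cis ring fusion. The fallback generates the same radical by single‑electron opening of an epoxide, with no hydride present, and sets out from 14. Buffered mCPBA (NaHCO3, CH2Cl2, 0 °C) should epoxidise only the electron‑rich methylene and give spiro‑epoxide F9. Cp2TiCl2 with Zn dust in THF (trivalent titanium) opens it to the tertiary C10 radical, now carrying C20–O–Ti, which should close 6‑endo onto the vinyl ketone to give the 20‑hydroxy decalone F10. Barton–McCombie deoxygenation through the imidazolyl thiocarbonate F11 (1,1′‑thiocarbonyldiimidazole; then Bu3SnH, AIBN, toluene, 110 °C) returns to the route at 15.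

Step 15 (C9 alkylation). Substitution at the neopentyl‑type α′ carbon may be slow enough for proton exchange, dialkylation or γ‑deprotonation at C5 to compete, and the C9 configuration then depends on a modest thermodynamic bias in the equilibration of step 16. The fallback sets C9 by hydrogenation instead and sets out from 20. Lithium dienolate 21 is added to tert‑butyl glyoxylate at −78 °C to give aldol adduct F12. MsCl/Et3N gives, through mesylate F13, the cross‑conjugated alkylidene enone F14. H2 over Pd/C should saturate both C6=C7 and C9=C11, delivering hydrogen to C9 from the face opposite the axial C10 methyl, and returns to the route at 24.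

**Further compounds**

F1 | step 5 | (S)‑4‑benzyl‑3‑propionyloxazolidin‑2‑one (purchased) | CCC(=O)N1[C@@H](Cc2ccccc2)COC1=O
F2 | step 5 | Z‑dibutylboron enolate of F1 (not isolated) | C/C=C(\OB(CCCC)CCCC)N1[C@@H](Cc2ccccc2)COC1=O
F3 | step 5 | (S)‑4‑benzyl‑3‑[(2S,3R)‑3‑hydroxy‑2‑methylpent‑4‑enoyl]oxazolidin‑2‑one | C=C[C@@H](O)[C@H](C)C(=O)N1[C@@H](Cc2ccccc2)COC1=O
F4 | step 5 | (1,4‑dioxaspiro[4.5]dec‑7‑en‑7‑yl)methyl (2S,3R)‑3‑hydroxy‑2‑methylpent‑4‑enoate | C=C[C@@H](O)[C@H](C)C(=O)OCC1=CCCC2(C1)OCCO2
F5 | step 5 | bis(trimethylsilyl) ketene acetal of F4 (not isolated) | C=C[C@@H](O[Si](C)(C)C)/C(C)=C(\O[Si](C)(C)C)OCC1=CCCC2(C1)OCCO2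
F6 | step 5 | (2S,3R)‑3‑hydroxy‑2‑methyl‑2‑[(8S)‑7‑methylidene‑1,4‑dioxaspiro[4.5]decan‑8‑yl]pent‑4‑enoic acid (C3 epimer of 11) | C=C[C@@H](O)[C@@](C)(C(=O)O)[C@H]1CCC2(OCCO2)CC1=C
F7 | step 5 | C3 epimer of diol 12 | C=C[C@@H](O)[C@@](C)(CO)[C@H]1CCC2(OCCO2)CC1=C
F8 | step 5 | C3 epimer of silyl ether 13 | C=C[C@@H](O)[C@@](C)(CO[Si](C)(C)C(C)(C)C)[C@H]1CCC2(OCCO2)CC1=C
F9 | step 9 | C10–C20 spiro‑epoxide of 14 (epimers at C10) | C=CC(=O)[C@@](C)(CO[Si](C)(C)C(C)(C)C)[C@H]1CCC2(OCCO2)CC13CO3
F10 | step 9 | 20‑hydroxy analogue of 15 (axial CH2OH on C10) | O=C1CC[C@@]2(CO)CC3(OCCO3)CC[C@@H]2[C@]1(C)CO[Si](C)(C)C(C)(C)C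
F11 | step 9 | O‑C20 imidazolyl thiocarbonate of F10 | O=C1CC[C@@]2(COC(=S)n3ccnc3)CC4(OCCO4)CC[C@@H]2[C@]1(C)CO[Si](C)(C)C(C)(C)C
F12 | step 15 | C9 glyoxylate aldol adduct of 20 (epimers at C9 and C11) | O1[C@@H]2CC[C@@]3(C)C(C(O)C(=O)OC(C)(C)C)C(=O)C=C[C@@H]3[C@]2(C)COC1(C)C
F13 | step 15 | C11 mesylate of F12 (not isolated) | O1[C@@H]2CC[C@@]3(C)C(C(OS(C)(=O)=O)C(=O)OC(C)(C)C)C(=O)C=C[C@@H]3[C@]2(C)COC1(C)C
F14 | step 15 | C9=C11 alkylidene enone tert‑butyl ester (E/Z mixture) | O1[C@@H]2CC[C@@]3(C)C(=CC(=O)OC(C)(C)C)C(=O)C=C[C@@H]3[C@]2(C)COC1(C)C
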